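Count the E standing per Q charged, and start from these runs.

| flask | L | Q | time |
|---|---|---|---|
| Sunday's | 200 mM | 2.00 mM |  |
| Friday's | 100 mM | 2.00 mM |  |
| Saturday's | 200 mM | 4.00 mM |  |
| Monday's | 200 mM | 2.00 mM | 8.0 h |

| Sunday's run: time / h | Sunday's run: [E] / mM | Friday's run: time / h | Friday's run: [E] / mM | Saturday's run: time / h | Saturday's run: [E] / mM |
|---|---|---|---|---|---|
| 0.57 | 14.0 | 0.57 | 10.1 | 0.57 | 26.2 |
| 1.1 | 23.7 | 1.1 | 16.0 | 1.1 | 42.1 |
| 1.7 | 31.3 | 1.7 | 22.7 | 1.7 | 54.1 |
| 2.3 | 36.7 | 2.3 | 25.4 | 2.3 | 62.1 |
| 2.9 | 40.5 | 2.9 | 27.0 | 2.9 | 67.3 |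
| 3.4 | 43.6 | 3.4 | 30.1 | 3.4 | 69.0 |
| 4.0 | 44.7 | 4.0 | 30.6 | 4.0 | 69.7 |

(readings scatter by 0.6 mM)

1. the exponent of [Q] in the starting rate at the charge of the Sunday's run (at the point where two percent of the L have become E)
2. the exponent of [L] in the starting rate at the charge of the Sunday's run (at the point where two percent of the L have become E) (one fixed amount of E, the same in the runs compared)
3. E in the Monday's run at 8.0 h, as a share of the L charged

- Overall: L -> E, with Q as catalyst.
- Constant volume, constant temperature.
- Bound and free are read together.
- An order is taken over about fifteen percent of the charge, up and down.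

In Sunday's run, the last reading over the Q charged was 22.4. I called this T, the apparent turnover number: E standing per Q charged, bound and free together, at 4.0 h. Sunday's last interval added 1.10 mM, against 14.0 mM in the first. E then stood at 22.4% of the L charged. So the E readings of Sunday's run were flattening by 4.0 h.

My zero was the same T in the three runs. I tested it. Saturday's run read 17.4 and Friday's run read 15.3, both lower than Sunday's. One number did not span the charges. But Monday's flask had Sunday's charge, so I used Sunday's T and took E as flat after the last reading. That gave a share of T times Q over L, or 22.4% at 8.0 h.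

The forecast gave 1 for Q, 0.4 for L and 24.8% for Monday's flask, higher than my share. Its ground was “the catalyst is dying, not L running out”.

The flask gave 1.1 for Q, 0.48 for L and 21.7% for Monday's flask.

    Q + L ⇌ QL, settled at all times (6.500 L mol⁻¹)
    QL ⇌ E + Q (25.13 h⁻¹, 133.9 L mol⁻¹ h⁻¹)
    QL → Jy + L (0.4860 h⁻¹)
    E → Wa (0.09792 h⁻¹)

Monday's flask ended at T = 21.7, close to Sunday's 22.4. E in Monday's run held near that count because of the conversion of QL into Jy + L together with the conversion of E into Wa. With the step to Jy taken away, Monday's run reached T = 35.4. With the step to Wa taken away instead, Monday's run reached T = 34.8.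

The data come from a simulation for an exercise.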